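**Plan**

Retrosynthesis: the two phenols are carried as benzyl ethers. The trans-3',4'-diol of pyran ring D lies between the C2' gem-dimethyl carbon and ring B, which is the oxidation pattern of the cis C3'=C4' alkene of a 2,2-dimethyl-2H-chromene. So the C4'–OH bond is cut first (water), then both C–O bonds of a C3'–C4' oxirane.
Next the C2–C6' bond between the chromanone and ring B is cut (arylboronic acid plus 7-benzyloxychromone), and ring D is opened at C4'–C4a' to an aryl 1,1-dimethylpropargyl ether of 2-(benzyloxy)-4-bromophenol.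
Forward: the ring B phenol is brominated and propargylated, ring D closes by Claisen rearrangement and electrocyclisation, the bromide becomes a boronic acid, and this is joined to the preformed ring A/ring C chromone. Oxirane formation, anti hydrolysis and debenzylation complete the route.
Stereochemistry: C2 (S) comes from a chiral pyridine-oxazoline palladium catalyst. C3' (R) and C4' come from the (R,R)-salen manganese epoxidation, which should give the (3'R,4'R)-oxirane; C4' is then inverted to S by backside attack of water.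

Key step: step 7

Remark: unprimed locants refer to the chroman-4-one (benzo ring A, pyranone ring C); primed locants refer to the 2,2-dimethylchroman unit (benzo ring B, pyran ring D; O1', C2', C3', C4', C4a', C5' to C8', C8a'), which carries the chromanone at C6'. The target is read from its SMILES as (2S,3'R,4'S) with a trans diol.

**Route**

Step 1
Reactants: 1 2-(benzyloxy)phenol
Product: 2 2-(benzyloxy)-4-bromophenol
Conditions: NBS (1.0 equiv), MeCN, −10 to 0 °C
Reagents that add atoms: N-bromosuccinimide, O=C1CCC(=O)N1Br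
Why: Electrophilic aromatic bromination with NBS in a polar solvent should occur para to the free hydroxyl, the strongest activating group, and leave the benzyl ether untouched.

Step 2
Reactants: 2 2-(benzyloxy)-4-bromophenol; 3 3-chloro-3-methylbut-1-yne
Product: 4 2-(benzyloxy)-4-bromo-1-[(2-methylbut-3-yn-2-yl)oxy]benzene
Conditions: K2CO3, KI, CuI (cat.), acetone, reflux
Reagents that add atoms: none
Why: Copper-assisted Williamson-type O-propargylation of the phenoxide with the tertiary propargylic chloride is the standard way to aryl 1,1-dimethylpropargyl ethers.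

Step 3
Reactants: 4 2-(benzyloxy)-4-bromo-1-[(2-methylbut-3-yn-2-yl)oxy]benzene
Product: 6 8-(benzyloxy)-6-bromo-2,2-dimethyl-2H-chromene, via allenylphenol 5 (not isolated)
Conditions: N,N-diethylaniline, 180 °C
Reagents that add atoms: none
Why: Thermal aromatic propargyl Claisen rearrangement to the only free ortho position gives the allenylphenol, which should close pyran ring D by a 1,5-hydrogen shift and 6π oxa-electrocyclisation.

Step 4
Reactants: 6 8-(benzyloxy)-6-bromo-2,2-dimethyl-2H-chromene
Product: 9 [8-(benzyloxy)-2,2-dimethyl-2H-chromen-6-yl]boronic acid, via aryllithium 7 (not isolated), via lithium aryltriisopropoxyborate 8 (not isolated)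
Conditions: n-BuLi, THF, −78 °C; B(OiPr)3, −78 °C to rt; 1 M HCl, 0 °C
Reagents that add atoms: triisopropyl borate, CC(C)OB(OC(C)C)OC(C)C; water, O
Why: Bromine–lithium exchange at −78 °C is faster than deprotonation or addition to the styrene-type alkene, and electrophilic borylation of the aryllithium followed by mild hydrolysis of the borate should give the boronic acid.

Step 5
Reactants: 10 7-hydroxy-4H-chromen-4-one
Product: 11 7-(benzyloxy)-4H-chromen-4-one
Conditions: BnBr, K2CO3, acetone, reflux
Reagents that add atoms: benzyl bromide, BrCc1ccccc1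
Why: Williamson ether synthesis on the acidic 7-hydroxyl with a weak carbonate base, which should not open the pyranone ring.

Step 6
Reactants: 9 [8-(benzyloxy)-2,2-dimethyl-2H-chromen-6-yl]boronic acid; 11 7-(benzyloxy)-4H-chromen-4-one
Product: 12 (2S)-7-(benzyloxy)-2-[8-(benzyloxy)-2,2-dimethyl-2H-chromen-6-yl]-2,3-dihydro-4H-chromen-4-one
Conditions: Pd(OCOCF3)2 (10 mol%), (R)-4-tert-butyl-2-(pyridin-2-yl)-4,5-dihydrooxazole (12 mol%), NH4PF6 (30 mol%), H2O (5 equiv), ClCH2CH2Cl, 60 °C
Reagents that add atoms: none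
Why: Palladium-catalysed asymmetric conjugate addition of an arylboronic acid to a chromone, in which transmetalation to the cationic divalent palladium pyridine-oxazoline complex, face-selective carbopalladation of C2=C3 and protonolysis of the palladium enolate by water form the C2–C6' bond; the (R)-ligand is chosen because the facial model known for the (S)-ligand with cyclic enones corresponds to the 2R flavanone, so C2 should be formed S, and the base-free medium avoids racemisation by retro-oxa-Michael opening.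

Step 7
Reactants: 12 (2S)-7-(benzyloxy)-2-[8-(benzyloxy)-2,2-dimethyl-2H-chromen-6-yl]-2,3-dihydro-4H-chromen-4-one
Product: 13 (2S)-7-(benzyloxy)-2-[(3R,4R)-8-(benzyloxy)-3,4-epoxy-2,2-dimethyl-3,4-dihydro-2H-chromen-6-yl]-2,3-dihydro-4H-chromen-4-one
Conditions: (R,R)-N,N'-bis(3,5-di-tert-butylsalicylidene)-1,2-cyclohexanediaminomanganese chloride (5 mol%), mCPBA (2 equiv), N-methylmorpholine N-oxide (5 equiv), CH2Cl2, −78 °C
Reagents that add atoms: m-chloroperbenzoic acid, OOC(=O)c1cccc(Cl)c1
Why: The peracid and the amine N-oxide convert the trivalent manganese salen chloride into a pentavalent oxomanganese species, which the cis-disubstituted, aryl-conjugated C3'=C4' alkene approaches side-on over the diamine backbone; oxygen is transferred stepwise through a benzylic radical at C4' that collapses at once, so both C–O bonds come from one oxo ligand on one alkene face. The closest known reaction type is the Jacobsen–Katsuki epoxidation of 2,2-dimethyl-2H-chromenes, which are among the best substrates for this catalyst. The oxirane closes by formal [2+1] oxygen-atom transfer, the second C–O bond forming by 3-exo collapse at C4', and is necessarily cis-fused to pyran ring D. C3' and C4' are both set by the (R,R)-diamine of the catalyst, which on this chromene class should give the (3R,4R)-oxirane; C2 is remote, has no influence and is not touched. The step needs selectivity for the alkene over the aryl ketone and over the uncatalysed peracid pathway, which the electron-rich styrene-type alkene, the low temperature and the N-oxide additive should secure, and it needs base-free conditions so that C2 does not epimerise.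

Step 8
Reactants: 13 (2S)-7-(benzyloxy)-2-[(3R,4R)-8-(benzyloxy)-3,4-epoxy-2,2-dimethyl-3,4-dihydro-2H-chromen-6-yl]-2,3-dihydro-4H-chromen-4-one
Product: 14 (2S)-7-(benzyloxy)-2-[(3R,4S)-8-(benzyloxy)-3,4-dihydroxy-2,2-dimethyl-3,4-dihydro-2H-chromen-6-yl]-2,3-dihydro-4H-chromen-4-one
Conditions: HClO4 (cat.), THF–H2O, 0 °C to rt
Reagents that add atoms: water, O
Why: Acid-catalysed epoxide hydrolysis in which water attacks the protonated oxirane at benzylic C4', activated by the ortho ring oxygen O1' and less hindered than C3' beside the gem-dimethyl carbon, from the face opposite the leaving oxygen, so C4' is inverted to S, C3' stays R and the trans diol results.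

Step 9
Reactants: 14 (2S)-7-(benzyloxy)-2-[(3R,4S)-8-(benzyloxy)-3,4-dihydroxy-2,2-dimethyl-3,4-dihydro-2H-chromen-6-yl]-2,3-dihydro-4H-chromen-4-one
Product: 15 (2S)-7-hydroxy-2-[(3R,4S)-3,4,8-trihydroxy-2,2-dimethyl-3,4-dihydro-2H-chromen-6-yl]-2,3-dihydro-4H-chromen-4-one
Conditions: H2 (1 atm), 10% Pd/C, EtOAc, rt
Reagents that add atoms: none
Why: Catalytic hydrogenolysis of the two aryl benzyl ethers over palladium on carbon in a neutral aprotic solvent, where these ethers should cleave much faster than the secondary benzylic alcohol, the cyclic benzylic ether of ring C or the electron-rich aryl ketone, and no stereocentre is touched.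

**Compound list**

1 | 2-(benzyloxy)phenol | Oc1ccccc1OCc1ccccc1 | starting material
2 | 2-(benzyloxy)-4-bromophenol | Oc1ccc(Br)cc1OCc1ccccc1 | intermediate
3 | 3-chloro-3-methylbut-1-yne | CC(C)(Cl)C#C | starting material
4 | 2-(benzyloxy)-4-bromo-1-[(2-methylbut-3-yn-2-yl)oxy]benzene | CC(C)(Oc1ccc(Br)cc1OCc1ccccc1)C#C | intermediate
5 | 2-(benzyloxy)-4-bromo-6-(3-methylbuta-1,2-dien-1-yl)phenol (allenylphenol, not isolated) | CC(C)=C=Cc1cc(Br)cc(OCc2ccccc2)c1O | intermediate
6 | 8-(benzyloxy)-6-bromo-2,2-dimethyl-2H-chromene | CC1(C)Oc2c(OCc3ccccc3)cc(Br)cc2C=C1 | intermediate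
7 | [8-(benzyloxy)-2,2-dimethyl-2H-chromen-6-yl]lithium (not isolated) | CC1(C)Oc2c(OCc3ccccc3)cc([Li])cc2C=C1 | intermediate
8 | lithium [8-(benzyloxy)-2,2-dimethyl-2H-chromen-6-yl]tri(propan-2-yloxy)borate (not isolated) | [Li+].CC(C)O[B-](OC(C)C)(OC(C)C)c1cc(OCc2ccccc2)c2OC(C)(C)C=Cc2c1 | intermediate
9 | [8-(benzyloxy)-2,2-dimethyl-2H-chromen-6-yl]boronic acid | CC1(C)Oc2c(OCc3ccccc3)cc(B(O)O)cc2C=C1 | intermediate
10 | 7-hydroxy-4H-chromen-4-one | O=c1ccoc2cc(O)ccc12 | starting material
11 | 7-(benzyloxy)-4H-chromen-4-one | O=c1ccoc2cc(OCc3ccccc3)ccc12 | intermediate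
12 | (2S)-7-(benzyloxy)-2-[8-(benzyloxy)-2,2-dimethyl-2H-chromen-6-yl]-2,3-dihydro-4H-chromen-4-one | CC1(C)Oc2c(OCc3ccccc3)cc([C@@H]3CC(=O)c4ccc(OCc5ccccc5)cc4O3)cc2C=C1 | intermediate
13 | (2S)-7-(benzyloxy)-2-[(3R,4R)-8-(benzyloxy)-3,4-epoxy-2,2-dimethyl-3,4-dihydro-2H-chromen-6-yl]-2,3-dihydro-4H-chromen-4-one | CC1(C)Oc2c(OCc3ccccc3)cc([C@@H]3CC(=O)c4ccc(OCc5ccccc5)cc4O3)cc2[C@H]3O[C@@H]13 | intermediate
14 | (2S)-7-(benzyloxy)-2-[(3R,4S)-8-(benzyloxy)-3,4-dihydroxy-2,2-dimethyl-3,4-dihydro-2H-chromen-6-yl]-2,3-dihydro-4H-chromen-4-one | CC1(C)Oc2c(OCc3ccccc3)cc([C@@H]3CC(=O)c4ccc(OCc5ccccc5)cc4O3)cc2[C@H](O)[C@H]1O | intermediate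
15 | (2S)-7-hydroxy-2-[(3R,4S)-3,4,8-trihydroxy-2,2-dimethyl-3,4-dihydro-2H-chromen-6-yl]-2,3-dihydro-4H-chromen-4-one (CNP0281318.3) | CC1(C)Oc2c(O)cc([C@@H]3CC(=O)c4ccc(O)cc4O3)cc2[C@H](O)[C@H]1O | target

**Step count and risks**

Total step count: 9. Longest linear sequence: 8 steps (steps 1, 2, 3, 4, 6, 7, 8 and 9, from 1 to 15); step 5 is a one-step side branch.

Step 6 is the most likely to fail. The electron-rich 7-alkoxychromone may insert too slowly into the aryl–palladium bond, so that protodeboronation of the boronic acid, arylation or oxidation of the chromene alkene by divalent palladium, or an insufficient or reversed facial preference takes over. If only the sense is reversed, the enantiomeric ligand is used. Otherwise the fallback replaces the catalytic C–C bond formation by a chalcone cyclisation with resolution. It sets out from bromide 6, which is lithiated (n-BuLi, THF, −78 °C) and formylated with DMF to 8-(benzyloxy)-2,2-dimethyl-2H-chromene-6-carbaldehyde F1. Claisen–Schmidt condensation of F1 with commercial 1-[4-(benzyloxy)-2-hydroxyphenyl]ethan-1-one (KOH, EtOH, rt) should give (E)-1-[4-(benzyloxy)-2-hydroxyphenyl]-3-[8-(benzyloxy)-2,2-dimethyl-2H-chromen-6-yl]prop-2-en-1-one F2. Oxa-Michael cyclisation (NaOAc, EtOH, reflux) should then give racemic 7-(benzyloxy)-2-[8-(benzyloxy)-2,2-dimethyl-2H-chromen-6-yl]-2,3-dihydro-4H-chromen-4-one F3. Preparative chromatography on a chiral stationary phase separates F3 into 12, where the route is rejoined, and the (2R)-enantiomer F4, which goes back into the NaOAc equilibration.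

Step 8 is the second risk. Ionisation of the protonated oxirane to a C4' benzylic cation stabilised by O1' would let water enter from both faces and erode the trans selectivity. The fallback changes from specific-acid hydrolysis to a nucleophilic opening by a carboxylate followed by ester cleavage. It sets out from 13, which is heated with 4-nitrobenzoic acid and catalytic tetrabutylammonium 4-nitrobenzoate in MeCN at 50 °C. In this buffered, non-ionising medium the carboxylate should displace the C4'–O bond from the back to give (3R,4S)-8-(benzyloxy)-6-[(2S)-7-(benzyloxy)-4-oxochroman-2-yl]-3-hydroxy-2,2-dimethylchroman-4-yl 4-nitrobenzoate F5. Mild methanolysis of F5 (NaN3, MeOH, 40 °C) comes back to the route at 14.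

Step 9 is the third risk. Over-reduction may occur: hydrogenolytic loss of the benzylic C4' hydroxyl, reductive opening of the C2–O1 bond of ring C, or reduction of the ketone. The fallback exchanges the protecting groups before the oxygenation, so that no hydrogenation is needed at the end. It sets out from 12, whose benzyl ethers are cleaved with BCl3 and pentamethylbenzene (CH2Cl2, −78 °C, the arene trapping the benzyl cation) to give (2S)-7-hydroxy-2-(8-hydroxy-2,2-dimethyl-2H-chromen-6-yl)chroman-4-one F6. Silylation (TBSCl, imidazole, DMF, rt) should give the bis(tert-butyldimethylsilyl) ether F7. The epoxidation of step 7 then gives the bis-silyl (3'R,4'R)-epoxide F8, and the hydrolysis of step 8 gives the bis-silyl (3'R,4'S)-diol F9. Removal of the aryl silyl ethers with HF·pyridine in THF at 0 °C comes back to the route at 15.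

**Further compounds**

F1 | step 6 | 8-(benzyloxy)-2,2-dimethyl-2H-chromene-6-carbaldehyde | CC1(C)Oc2c(OCc3ccccc3)cc(C=O)cc2C=C1
F2 | step 6 | (E)-1-[4-(benzyloxy)-2-hydroxyphenyl]-3-[8-(benzyloxy)-2,2-dimethyl-2H-chromen-6-yl]prop-2-en-1-one | CC1(C)Oc2c(OCc3ccccc3)cc(/C=C/C(=O)c3ccc(OCc4ccccc4)cc3O)cc2C=C1
F3 | step 6 | racemic 7-(benzyloxy)-2-[8-(benzyloxy)-2,2-dimethyl-2H-chromen-6-yl]-2,3-dihydro-4H-chromen-4-one | CC1(C)Oc2c(OCc3ccccc3)cc(C3CC(=O)c4ccc(OCc5ccccc5)cc4O3)cc2C=C1
F4 | step 6 | (2R)-7-(benzyloxy)-2-[8-(benzyloxy)-2,2-dimethyl-2H-chromen-6-yl]-2,3-dihydro-4H-chromen-4-one | CC1(C)Oc2c(OCc3ccccc3)cc([C@H]3CC(=O)c4ccc(OCc5ccccc5)cc4O3)cc2C=C1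
F5 | step 8 | (3R,4S)-8-(benzyloxy)-6-[(2S)-7-(benzyloxy)-4-oxochroman-2-yl]-3-hydroxy-2,2-dimethylchroman-4-yl 4-nitrobenzoate | CC1(C)Oc2c(OCc3ccccc3)cc([C@@H]3CC(=O)c4ccc(OCc5ccccc5)cc4O3)cc2[C@H](OC(=O)c2ccc(cc2)[N+](=O)[O-])[C@H]1O
F6 | step 9 | (2S)-7-hydroxy-2-(8-hydroxy-2,2-dimethyl-2H-chromen-6-yl)-2,3-dihydro-4H-chromen-4-one | CC1(C)Oc2c(O)cc([C@@H]3CC(=O)c4ccc(O)cc4O3)cc2C=C1
F7 | step 9 | (2S)-7-[(tert-butyldimethylsilyl)oxy]-2-{8-[(tert-butyldimethylsilyl)oxy]-2,2-dimethyl-2H-chromen-6-yl}-2,3-dihydro-4H-chromen-4-one | CC1(C)Oc2c(O[Si](C)(C)C(C)(C)C)cc([C@@H]3CC(=O)c4ccc(O[Si](C)(C)C(C)(C)C)cc4O3)cc2C=C1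
F8 | step 9 | (2S)-7-[(tert-butyldimethylsilyl)oxy]-2-{(3R,4R)-8-[(tert-butyldimethylsilyl)oxy]-3,4-epoxy-2,2-dimethyl-3,4-dihydro-2H-chromen-6-yl}-2,3-dihydro-4H-chromen-4-one | CC1(C)Oc2c(O[Si](C)(C)C(C)(C)C)cc([C@@H]3CC(=O)c4ccc(O[Si](C)(C)C(C)(C)C)cc4O3)cc2[C@H]3O[C@@H]13
F9 | step 9 | (2S)-7-[(tert-butyldimethylsilyl)oxy]-2-{(3R,4S)-8-[(tert-butyldimethylsilyl)oxy]-3,4-dihydroxy-2,2-dimethyl-3,4-dihydro-2H-chromen-6-yl}-2,3-dihydro-4H-chromen-4-one | CC1(C)Oc2c(O[Si](C)(C)C(C)(C)C)cc([C@@H]3CC(=O)c4ccc(O[Si](C)(C)C(C)(C)C)cc4O3)cc2[C@H](O)[C@H]1O
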